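The runs come from a simulation with constants of no real substance.

At 40 min the gamma flask reads 0.1018 M of Prd, and its last 8.00 min added just 0.00220 M, with a scatter of 8 × 10⁻⁴ M on each reading.

| setting | gamma | epsilon | delta | zeta |
|---|---|---|---|---|
| Sub | 0.250 M | 0.150 M | 0.250 M | 0.250 M |
| Rgt | 0.250 M | 0.150 M | 0.250 M | 0.250 M |
| Cat | 0.00250 M | 0.00250 M | 0.00130 M | 0.00250 M |
| Prd |  |  |  | 0.0750 M |
| time |  |  |  | 40 min |

- gamma run (time / min: [Prd] / M): 8.0: 0.0588; 16: 0.0844; 24: 0.0946; 32: 0.0996; 40: 0.1018
- epsilon run (time / min: [Prd] / M): 8.0: 0.0397; 16: 0.0545; 24: 0.0582; 32: 0.0618; 40: 0.0607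
- delta run (time / min: [Prd] / M): 8.0: 0.0327; 16: 0.0495; 24: 0.0577; 32: 0.0631; 40: 0.0649

(readings scatter by 8 × 10⁻⁴ M)

- Overall: Sub + Rgt -> Prd, with Cat as catalyst.
- Constant volume, constant temperature.
- What is held in complexes is read along with the free species.
- An order is taken over about fifteen percent of the charge, up and down.
- A share of Prd counts the Prd that was charged too.

* reaction order in [Cat] at the outset, round the charge of the gamma run, defined at two percent of the Sub turned into Prd
* Prd in the zeta run at 40 min, as a share of the Sub charged

**How far does gamma get?** It gets to 40.7%. This is f, the stall share: the Prd made by the last reading, over the Sub charged.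

**Is that an equilibrium?** Then K = [Prd]/([Sub][Rgt]) should repeat. Gamma gives 4.64 /M, epsilon 7.61 /M. It does not repeat, but f does: epsilon has 40.5%.

**So is f a property of the flask?** Of its charge of Cat, at least. Delta, with 0.00130 M of Cat, has 26.0%. Gamma and epsilon, with different charges of Sub and Rgt, read the same f within scatter, and delta, with less Cat than gamma, reads a lower one.

**And the order in Cat?** The first readings of gamma and delta give 0.897. But gamma has by then turned 23.5% of its Sub and delta 13.1%, so gamma has bent further and the ratio reads low. I commit to first order.

**Zeta is gamma plus 0.0750 M of Prd. Won't that Prd hold it back?** That is the weak spot. Gamma stalls with more Prd present than epsilon, yet with the same f within scatter, so no brake shows. Zeta, though, goes beyond any level read here. Taking f over unchanged, I reckon 70.7%.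

The forecast gives 1.05 for the order and 70% for zeta, holding that “added Prd shouldn't change the conversion reached”.

The flask gives an order of 1.0 and 71.0% for zeta.

    Cat + Sub → Z + Byp (127.2 /M/min)
    Z + Rgt → Prd + Cat (108.0 /M/min)
    Rgt → E (0.2940 /min)
    Sub + Rgt ⇌ Sub.Rgt, settled at all times (35.20 /M)

Zeta made 41.0% of its Sub, beside the 40.7% of gamma. Its stall comes from Rgt turning into E, since Z needs Rgt to give Prd and return Cat. The same zeta flask without that reaction reaches 122% at 40 min, which means 92.4% of its Sub turned into Prd by that time.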